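**Assumptions:** The drawn [C@@H] centre is (2S), so the target is (2S)-5'-prenylhesperetin. I treat 2,4,6-tribromoanisole, prenyl bromide and 5,7-dihydroxychromone (CAS 31721-94-5) as catalogue compounds.

## Retrosynthetic overview
1. Target 9 comes from neutral removal of two acetates from 8, with no chalcone at any stage.
2. The key disconnection is C2–C1'. A Rh(I)-catalysed enantioselective 1,4-addition of arylboronic acid 5 to 5,7-diacetoxychromone 7 forms this bond and sets C2 (S) in one step.
3. Boronic acid 5 comes from 2,4,6-tribromoanisole by three programmed Br/metal exchanges: ortho Br to prenyl, second ortho Br to OH, para Br to B(OH)2.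
4. Chromone 7 comes from 5,7-dihydroxychromone by acetylation.
5. No ring is built. The A/C bicycle is bought as the chromone and the B ring as the anisole. The C ring only changes from sp2 to sp3 at C2 in the key step.

## Route

**Step 1**
Reactants: 1, 2,4,6-tribromoanisole; 2, prenyl bromide
Product: 3, 1,5-dibromo-2-methoxy-3-(3-methylbut-2-enyl)benzene (2,4-dibromo-6-prenylanisole)
Conditions: n-BuLi (1.0 equiv), Et2O, −78 °C, 20 min; CuBr·SMe2 (1.0 equiv); 2 (1.3 equiv), −78 °C → 0 °C
Reagents that add atoms: prenyl bromide (2), CC(C)=CCBr
Why: This is a regioselective bromine–lithium exchange in which OMe directs exchange to a flanking bromide (O→Li coordination and inductive stabilisation; the two ortho bromides are equivalent), and the derived arylcopper then undergoes SN2-type allylic substitution at the unhindered CH2 of prenyl bromide to give the linear prenyl arene.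

**Step 2**
Reactants: 3
Product: 4, 5-bromo-2-methoxy-3-(3-methylbut-2-enyl)phenol
Conditions: n-BuLi (1.05 equiv), Et2O, −78 °C, 30 min; B(OMe)3 (1.5 equiv), −78 °C → rt; then 30% H2O2, aq NaOH, 0 °C → rt
Reagents that add atoms: hydrogen peroxide, OO (supplies the phenol oxygen; B(OMe)3 is only a transient carrier)
Why: A second OMe-directed bromine–lithium exchange takes the remaining ortho bromide rather than the para one, and borate trapping followed by boronate oxidation (1,2-aryl shift from B to O) gives the phenol without touching the unactivated trisubstituted alkene or the para bromide.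

**Step 3**
Reactants: 4
Product: 5, [3-hydroxy-4-methoxy-5-(3-methylbut-2-enyl)phenyl]boronic acid
Conditions: NaH (1.1 equiv), THF, 0 °C; t-BuLi (2.1 equiv), −78 °C, 10 min; B(OiPr)3 (3 equiv), −78 °C → rt; aq NH4Cl/dilute HCl to pH 5–6
Reagents that add atoms: triisopropyl borate, CC(C)OB(OC(C)C)OC(C)C; water, O
Why: This is a lithiation–borylation in which the phenol is masked as its sodium salt, t-BuLi exchanges the last bromide within minutes at −78 °C (faster than deprotonation of the allylic/benzylic CH2), and borate capture with mild hydrolysis gives the boronic acid with no protecting group.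

**Step 4**
Reactants: 6, 5,7-dihydroxy-4H-chromen-4-one
Product: 7, 4-oxo-4H-chromene-5,7-diyl diacetate (5,7-diacetoxychromone)
Conditions: Ac2O (4 equiv), pyridine, DMAP (cat.), rt
Reagents that add atoms: acetic anhydride, CC(=O)OC(C)=O
Why: This O-acylation masks the acidic 7-OH and the chelating 5-OH (an acac-like ligand for Rh) and, because acetates donate less than OH or OR, raises the electrophilicity of C2.

**Step 5 (key step)**
Reactants: 5 (1.5 equiv); 7
Product: 8, (2S)-2-[3-hydroxy-4-methoxy-5-(3-methylbut-2-enyl)phenyl]-4-oxochromane-5,7-diyl diacetate
Conditions: [Rh(OH)(cod)]2 (1.5 mol %), (S)-MeO-F12-BIPHEP (3.3 mol %), CH2Cl2/H2O 10:1, 25 °C, no added base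
Reagents that add atoms: none (the C3 hydrogen comes from water)
Why: In this Hayashi–Miyaura asymmetric 1,4-addition, the aryl–Rh(I) formed by transmetalation carbometalates the chromone C2=C3 bond on the C2 Re face inside the (S)-biaryl bisphosphine pocket (same sense as (S)-BINAP with cyclohexenone), and fast base-free protonolysis of the oxa-π-allyl Rh enolate by water releases the (2S)-flavanone before β-aryloxide elimination or 1,2-addition can compete.

**Step 6**
Reactants: 8
Product: 9, (2S)-5,7-dihydroxy-2-[3-hydroxy-4-methoxy-5-(3-methylbut-2-enyl)phenyl]-2,3-dihydro-4H-chromen-4-one (target)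
Conditions: NH4OAc (8 equiv), MeOH/H2O 4:1, rt, 8–16 h
Reagents that add atoms: none
Why: Neutral ammonium acetate-mediated solvolysis of the aryl acetates (acyl transfer) frees both phenols at about pH 7, so no enolate or retro-oxa-Michael ring opening occurs, C2 stays (S) (there is no 4'-OH, so no quinone-methide pathway), and the prenyl group sees no acid.

## Compound list
1 | 2,4,6-tribromoanisole | COc1c(Br)cc(Br)cc1Br | starting material
2 | prenyl bromide | CC(C)=CCBr | starting material
3 | 1,5-dibromo-2-methoxy-3-prenylbenzene | COc1c(Br)cc(Br)cc1CC=C(C)C | intermediate
4 | 5-bromo-2-methoxy-3-prenylphenol | COc1c(O)cc(Br)cc1CC=C(C)C | intermediate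
5 | (3-hydroxy-4-methoxy-5-prenylphenyl)boronic acid | COc1c(O)cc(B(O)O)cc1CC=C(C)C | intermediate
6 | 5,7-dihydroxychromone | O=c1ccoc2cc(O)cc(O)c12 | starting material
7 | 5,7-diacetoxychromone | CC(=O)Oc1cc(OC(C)=O)c2c(c1)occc2=O | intermediate
8 | (2S)-5,7-diacetoxy-3'-hydroxy-4'-methoxy-5'-prenylflavanone | COc1c(O)cc([C@@H]2CC(=O)c3c(OC(C)=O)cc(OC(C)=O)cc3O2)cc1CC=C(C)C | intermediate
9 | (2S)-5,7,3'-trihydroxy-4'-methoxy-5'-prenylflavanone | COc1c(O)cc([C@@H]2CC(=O)c3c(O)cc(O)cc3O2)cc1CC=C(C)C | target

## Summary
**Total steps:** 6
**Longest linear sequence:** 5 (1 → 3 → 4 → 5 → 8 → 9)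

**Three steps most likely to fail**

1. **Step 5.** The risks are a sluggish oxygenated chromone, ring opening to the chalcone, partial acetate loss, and a sense of induction assigned only by analogy. Confirm the configuration by chiral HPLC and CD (2S shows a negative band near 290 nm and a positive band near 330 nm), and use the (R)-ligand if the sense is reversed.
   Fallback: set the stereocentre as a carbinol instead.
   - O-silylate 4, then lithiate and quench with DMF to give the aldehyde.
   - Build the (R)-β-hydroxy ketone ArCH(OH)CH2C(O)Ar' by an enantioselective aldol, or by asymmetric transfer hydrogenation of the 1,3-diketone made with MOM-protected phloroacetophenone.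
   - Close the C ring by intramolecular Mitsunobu etherification, which inverts (R) to (S).

2. **Step 2 (and Step 1).** The risk is ortho versus para selectivity in the Br/Li exchange, or halogen scrambling.
   Fallback: start from 2,6-dibromoanisole, which has no para bromide and so no regiochemical question. Carry out the same prenylation and hydroxylation, then O-silylate. Install boron last by sterically controlled Ir-catalysed C–H borylation, since only the position meta to both flanking groups is open.

3. **Step 3.** The risks are poor exchange on the insoluble phenoxide, allylic/benzylic deprotonation, and protodeboronation during work-up.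
   Fallback: avoid organolithium chemistry. Acetylate 4, run a Pd-catalysed Miyaura borylation (B2pin2, KOAc), and convert the product with KHF2 to the aryltrifluoroborate. Use that salt as the aryl donor in the Rh step. The third acetate then comes off in Step 6.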